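**Retrosynthetic overview**
- Target ⇐ global O‑demethylation and C3–C4 dehydrogenation of a saturated, tetra‑O‑methylated bicyclo[3.2.1]octane‑2,8‑dione.
- Bicyclic core ⇐ one‑carbon ring expansion of an all‑trans 4‑(diazoacetyl)‑2,3‑diarylcyclohexanone: the diazo carbon inserts across the ring into the C(=O)–CH(aryl) bond, forming the cyclopentanone, the cyclohexanedione and the bridgehead 1,3‑diketone in one event.
- Diazoketone ⇐ cyclohexanone acid ⇐ regiospecific α‑arylation (4‑bromoanisole) of the enol silane delivered by a Diels–Alder reaction.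
- Diels–Alder adduct ⇐ 2‑silyloxy‑4‑aryl diene (1,3‑dimethoxybenzene + methyl vinyl ketone) + 5‑aryl‑pentadienoate (4‑iodoanisole + methyl pentadienoate), under a chiral Lewis acid.
- Ring order: cyclohexane ring first (Diels–Alder), then both rings of the bicycle together in the ring expansion.

Assumption: O‑methyl protecting groups are not counted in the size of the building blocks (without them: resorcinol, 4‑iodophenol, 4‑bromophenol); the sense of induction of the oxazaborolidine catalyst in step 4 is taken from Corey's model and has not been verified here, its antipode being equally available.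

**Step 1**
Reactants: 1 1,3‑dimethoxybenzene; 2 but‑3‑en‑2‑one
Product: 4 (3E)‑4‑(3,5‑dimethoxyphenyl)but‑3‑en‑2‑one, via arylboronate 3 (not isolated)
Conditions: [Ir(OMe)(cod)]2 (1 mol %), 4,4′‑di‑tert‑butyl‑2,2′‑bipyridine, B2pin2 (1.0 equiv), THF, 80 °C; evaporate; Pd(OAc)2 (5 mol %), 2,9‑dimethyl‑1,10‑phenanthroline, 2 (2 equiv), O2 (1 atm), DMF, 50 °C
Reagents that add atoms: none
Why: Sterically governed C–H borylation occurs only at the position meta to both methoxy groups, and the base‑free oxidative (boron) Heck reaction with the enone gives the E‑alkene.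

**Step 2**
Reactants: 4 (3E)‑4‑(3,5‑dimethoxyphenyl)but‑3‑en‑2‑one
Product: 5 {[(3E)‑4‑(3,5‑dimethoxyphenyl)buta‑1,3‑dien‑2‑yl]oxy}tri(propan‑2‑yl)silane
Conditions: iPr3SiOTf (1.1 equiv), Et3N (1.5 equiv), CH2Cl2, 0 °C
Reagents that add atoms: tri(propan‑2‑yl)silyl trifluoromethanesulfonate, CC(C)[Si](OS(=O)(=O)C(F)(F)F)(C(C)C)C(C)C
Why: Soft enolisation/O‑silylation of a methyl enone, whose only enolisable position is the methyl group, gives the 2‑silyloxy diene.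

**Step 3**
Reactants: 6 1‑iodo‑4‑methoxybenzene; 7 methyl (2E)‑penta‑2,4‑dienoate
Product: 8 methyl (2E,4E)‑5‑(4‑methoxyphenyl)penta‑2,4‑dienoate
Conditions: Pd(OAc)2 (3 mol %), P(o‑tol)3 (6 mol %), Et3N (2 equiv), MeCN, 80 °C
Reagents that add atoms: none
Why: Mizoroki–Heck arylation takes place at the terminal vinyl carbon of the dienoate and gives the E,E‑diene.

**Step 4**
Reactants: 5 {[(3E)‑4‑(3,5‑dimethoxyphenyl)buta‑1,3‑dien‑2‑yl]oxy}tri(propan‑2‑yl)silane; 8 methyl (2E,4E)‑5‑(4‑methoxyphenyl)penta‑2,4‑dienoate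
Product: 9 methyl (1S,2R,6S)‑2‑(3,5‑dimethoxyphenyl)‑6‑[(E)‑2‑(4‑methoxyphenyl)ethenyl]‑4‑{[tri(propan‑2‑yl)silyl]oxy}cyclohex‑3‑ene‑1‑carboxylate
Conditions: (R)‑1‑(2‑methylphenyl)‑3,3‑diphenyltetrahydro‑1H,3H‑pyrrolo[1,2‑c][1,3,2]oxazaborole (10 mol %), AlBr3 (8 mol %), CH2Cl2, −40 → −20 °C; minor exo adduct removed by chromatography
Reagents that add atoms: none
Why: In this normal‑demand Diels–Alder reaction the 2‑silyloxy ("para") and 4‑aryl ("ortho") effects both put the ester carbon next to the aryl‑bearing carbon, and the AlBr3‑activated chiral oxazaborolidine (Corey‑type cationic Lewis acid) bound to the enoate enforces endo addition to one face, which sets C2 (R), the only centre not later equilibrated (C1) or erased (C6).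

**Step 5**
Reactants: 9 methyl (1S,2R,6S)‑2‑(3,5‑dimethoxyphenyl)‑6‑[(E)‑2‑(4‑methoxyphenyl)ethenyl]‑4‑{[tri(propan‑2‑yl)silyl]oxy}cyclohex‑3‑ene‑1‑carboxylate; 10 1‑bromo‑4‑methoxybenzene
Product: 12 (1R,2R,3S,6S)‑2‑(3,5‑dimethoxyphenyl)‑3‑(4‑methoxyphenyl)‑6‑[(E)‑2‑(4‑methoxyphenyl)ethenyl]‑4‑oxocyclohexane‑1‑carboxylic acid, via keto ester 11 (not isolated)
Conditions: Pd(dba)2 (3 mol %), P(tBu)3 (6 mol %), ZnF2 (0.6 equiv), CsF (0.4 equiv), DMF, 85 °C; then LiOH (6 equiv), MeOH/H2O, 55 °C; HCl work‑up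
Reagents that add atoms: lithium hydroxide, [Li+].[OH-]
Why: Fluoride releases the regiodefined enolate of the enol silane for α‑arylation with Pd(dba)2/P(tBu)3 at that carbon only, and hot hydroxide then saponifies the ester and equilibrates the two epimerisable centres (C1 next to the ester, C3 next to the ketone) to the isomer with the carboxyl and both aryl groups equatorial (carboxyl trans to the neighbouring aryl, aryls trans).

**Step 6**
Reactants: 12 (1R,2R,3S,6S)‑2‑(3,5‑dimethoxyphenyl)‑3‑(4‑methoxyphenyl)‑6‑[(E)‑2‑(4‑methoxyphenyl)ethenyl]‑4‑oxocyclohexane‑1‑carboxylic acid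
Product: 14 (2S,3S,4R,5S)‑4‑(2‑diazoacetyl)‑3‑(3,5‑dimethoxyphenyl)‑2‑(4‑methoxyphenyl)‑5‑[(E)‑2‑(4‑methoxyphenyl)ethenyl]cyclohexan‑1‑one, via acid chloride 13 (not isolated)
Conditions: (COCl)2, DMF (cat.), CH2Cl2, 0 → 23 °C; evaporate; CH2N2 (3 equiv), Et2O/THF, 0 °C
Reagents that add atoms: diazomethane, C=[N+]=[N-]
Why: Acylation of diazomethane by the acid chloride (first stage of the Arndt–Eistert sequence) gives the diazomethyl ketone without base, so the α‑stereocentre is untouched.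

**Step 7**
Reactants: 14 (2S,3S,4R,5S)‑4‑(2‑diazoacetyl)‑3‑(3,5‑dimethoxyphenyl)‑2‑(4‑methoxyphenyl)‑5‑[(E)‑2‑(4‑methoxyphenyl)ethenyl]cyclohexan‑1‑one
Product: 16 (1R,4S,5R,6R,7R)‑6‑(3,5‑dimethoxyphenyl)‑7‑(4‑methoxyphenyl)‑4‑[(E)‑2‑(4‑methoxyphenyl)ethenyl]bicyclo[3.2.1]octane‑2,8‑dione, via diazonium betaine 15 (not isolated)
Conditions: Sc(OTf)3 (20 mol %), CH2Cl2 (0.01 M, slow addition of 14), −20 → 23 °C
Reagents that add atoms: none
Why: Proposed new method: the nucleophilic diazo carbon adds across the boat cyclohexanone to the Sc(OTf)3‑activated ring ketone to give the bicyclo[2.2.2]octane β‑oxido diazonium 15, in which epoxide closure is geometrically impossible (O and N2 gauche) and, with N2 turned to the unhindered CH2 bridge, only the benzylic C–C bond is antiperiplanar to C–N2, so this carbon shifts with retention as N2 leaves, expanding the ring by one carbon, forming the non‑enolisable bridgehead 1,3‑diketone irreversibly and fixing the new bridgehead centre by ring constraint; the closest known reaction is the Lewis‑acid‑promoted Tiffeneau–Demjanov‑type homologation of ketones with α‑diazo carbonyl compounds, known only intermolecularly.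

**Step 8**
Reactants: 16 (1R,4S,5R,6R,7R)‑6‑(3,5‑dimethoxyphenyl)‑7‑(4‑methoxyphenyl)‑4‑[(E)‑2‑(4‑methoxyphenyl)ethenyl]bicyclo[3.2.1]octane‑2,8‑dione
Product: 17 (1R,5S,6R,7R)‑6‑(3,5‑dimethoxyphenyl)‑7‑(4‑methoxyphenyl)‑4‑[(E)‑2‑(4‑methoxyphenyl)ethenyl]bicyclo[3.2.1]oct‑3‑ene‑2,8‑dione
Conditions: IBX (1.5 equiv), 4‑methoxypyridine N‑oxide (1.5 equiv), DMSO, 23 °C
Reagents that add atoms: none
Why: IBX dehydrogenation of a ketone (Nicolaou) can only act at C3–C4, because every other α‑carbon of the two ketones is a bridgehead, and it removes the C4 stereocentre to give the styryl‑conjugated enone.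

**Step 9**
Reactants: 17 (1R,5S,6R,7R)‑6‑(3,5‑dimethoxyphenyl)‑7‑(4‑methoxyphenyl)‑4‑[(E)‑2‑(4‑methoxyphenyl)ethenyl]bicyclo[3.2.1]oct‑3‑ene‑2,8‑dione
Product: 18 (1R,5S,6R,7R)‑6‑(3,5‑dihydroxyphenyl)‑7‑(4‑hydroxyphenyl)‑4‑[(E)‑2‑(4‑hydroxyphenyl)ethenyl]bicyclo[3.2.1]oct‑3‑ene‑2,8‑dione
Conditions: BBr3 (10 equiv), CH2Cl2, −78 → 0 °C; then H2O
Reagents that add atoms: none
Why: Lewis‑acid cleavage of the four aryl methyl ethers at low temperature avoids base, which would open the bridgehead 1,3‑diketone by retro‑Claisen cleavage, and leaves all four stereocentres untouched.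

**Compound list**
1 | 1,3‑dimethoxybenzene | COc1cccc(OC)c1 | starting material
2 | but‑3‑en‑2‑one | CC(=O)C=C | starting material
3 | 2‑(3,5‑dimethoxyphenyl)‑4,4,5,5‑tetramethyl‑1,3,2‑dioxaborolane | COc1cc(OC)cc(c1)B1OC(C)(C)C(C)(C)O1 | intermediate
4 | (3E)‑4‑(3,5‑dimethoxyphenyl)but‑3‑en‑2‑one | CC(=O)/C=C/c1cc(OC)cc(OC)c1 | intermediate
5 | {[(3E)‑4‑(3,5‑dimethoxyphenyl)buta‑1,3‑dien‑2‑yl]oxy}tri(propan‑2‑yl)silane | C=C(O[Si](C(C)C)(C(C)C)C(C)C)/C=C/c1cc(OC)cc(OC)c1 | intermediate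
6 | 1‑iodo‑4‑methoxybenzene | COc1ccc(I)cc1 | starting material
7 | methyl (2E)‑penta‑2,4‑dienoate | COC(=O)/C=C/C=C | starting material
8 | methyl (2E,4E)‑5‑(4‑methoxyphenyl)penta‑2,4‑dienoate | COC(=O)/C=C/C=C/c1ccc(OC)cc1 | intermediate
9 | methyl (1S,2R,6S)‑2‑(3,5‑dimethoxyphenyl)‑6‑[(E)‑2‑(4‑methoxyphenyl)ethenyl]‑4‑{[tri(propan‑2‑yl)silyl]oxy}cyclohex‑3‑ene‑1‑carboxylate | COC(=O)[C@@H]1[C@H](c2cc(OC)cc(OC)c2)C=C(O[Si](C(C)C)(C(C)C)C(C)C)C[C@H]1/C=C/c1ccc(OC)cc1 | intermediate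
10 | 1‑bromo‑4‑methoxybenzene | COc1ccc(Br)cc1 | starting material
11 | methyl (1S,2R,3S,6S)‑2‑(3,5‑dimethoxyphenyl)‑3‑(4‑methoxyphenyl)‑6‑[(E)‑2‑(4‑methoxyphenyl)ethenyl]‑4‑oxocyclohexane‑1‑carboxylate | O=C1C[C@@H](/C=C/c2ccc(OC)cc2)[C@H](C(=O)OC)[C@H](c2cc(OC)cc(OC)c2)[C@H]1c1ccc(OC)cc1 | intermediate
12 | (1R,2R,3S,6S)‑2‑(3,5‑dimethoxyphenyl)‑3‑(4‑methoxyphenyl)‑6‑[(E)‑2‑(4‑methoxyphenyl)ethenyl]‑4‑oxocyclohexane‑1‑carboxylic acid | O=C1C[C@@H](/C=C/c2ccc(OC)cc2)[C@@H](C(=O)O)[C@H](c2cc(OC)cc(OC)c2)[C@H]1c1ccc(OC)cc1 | intermediate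
13 | (1R,2R,3S,6S)‑2‑(3,5‑dimethoxyphenyl)‑3‑(4‑methoxyphenyl)‑6‑[(E)‑2‑(4‑methoxyphenyl)ethenyl]‑4‑oxocyclohexane‑1‑carbonyl chloride | O=C1C[C@@H](/C=C/c2ccc(OC)cc2)[C@@H](C(=O)Cl)[C@H](c2cc(OC)cc(OC)c2)[C@H]1c1ccc(OC)cc1 | intermediate
14 | (2S,3S,4R,5S)‑4‑(2‑diazoacetyl)‑3‑(3,5‑dimethoxyphenyl)‑2‑(4‑methoxyphenyl)‑5‑[(E)‑2‑(4‑methoxyphenyl)ethenyl]cyclohexan‑1‑one | O=C1C[C@@H](/C=C/c2ccc(OC)cc2)[C@@H](C(=O)C=[N+]=[N-])[C@H](c2cc(OC)cc(OC)c2)[C@H]1c1ccc(OC)cc1 | intermediate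
15 | 3‑diazonio‑6‑(3,5‑dimethoxyphenyl)‑5‑(4‑methoxyphenyl)‑7‑[(E)‑2‑(4‑methoxyphenyl)ethenyl]‑2‑oxobicyclo[2.2.2]octan‑4‑olate (scandium‑bound betaine; N2 on C3 turned to the C7–C8 bridge, other centres as in 14) | [O-][C@@]12C[C@@H](/C=C/c3ccc(OC)cc3)[C@@H](C(=O)[C@H]1[N+]#N)[C@H](c1cc(OC)cc(OC)c1)[C@H]2c1ccc(OC)cc1 | intermediate
16 | (1R,4S,5R,6R,7R)‑6‑(3,5‑dimethoxyphenyl)‑7‑(4‑methoxyphenyl)‑4‑[(E)‑2‑(4‑methoxyphenyl)ethenyl]bicyclo[3.2.1]octane‑2,8‑dione | O=C1C[C@@H](/C=C/c2ccc(OC)cc2)[C@H]2C(=O)[C@@H]1[C@H](c1ccc(OC)cc1)[C@H]2c1cc(OC)cc(OC)c1 | intermediate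
17 | (1R,5S,6R,7R)‑6‑(3,5‑dimethoxyphenyl)‑7‑(4‑methoxyphenyl)‑4‑[(E)‑2‑(4‑methoxyphenyl)ethenyl]bicyclo[3.2.1]oct‑3‑ene‑2,8‑dione | O=C1C=C(/C=C/c2ccc(OC)cc2)[C@H]2C(=O)[C@@H]1[C@H](c1ccc(OC)cc1)[C@H]2c1cc(OC)cc(OC)c1 | intermediate
18 | (1R,5S,6R,7R)‑6‑(3,5‑dihydroxyphenyl)‑7‑(4‑hydroxyphenyl)‑4‑[(E)‑2‑(4‑hydroxyphenyl)ethenyl]bicyclo[3.2.1]oct‑3‑ene‑2,8‑dione | O=C1C=C(/C=C/c2ccc(O)cc2)[C@H]2C(=O)[C@@H]1[C@H](c1ccc(O)cc1)[C@H]2c1cc(O)cc(O)c1 | target

**Totals and risks**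
Total step count: 9. Longest linear sequence: 8 steps (1, 2, 4, 5, 6, 7, 8, 9); step 3 is the side branch.

The three steps most likely to fail:

Step 4. The β‑substituted enoate is a weak dienophile, the enol silane can be attacked by the acid catalyst, and the final enantiopurity needs both face and endo control (the exo adduct leads into the enantiomeric series). The fallback sets out from 5 and 8: an uncatalysed Diels–Alder reaction (toluene, 130 °C, sealed tube) gives the racemic endo adduct F1, which under the conditions of step 5 gives the racemic acid F2. Classical resolution with the enantiomer of 1‑phenylethylamine found suitable in a two‑run screen (crystallisation from ethanol) gives the 1‑phenylethylammonium salt F3 of the wanted enantiomer, and acidification brings the material back to the route at 12.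

Step 5. The arylation builds a hindered, epimerisable benzylic centre next to an aryl‑bearing carbon, and the enolate could equilibrate before coupling. The fallback sets out from 9 and uses electrophilic arylation instead: (4‑methoxyphenyl)(2,4,6‑trimethylphenyl)iodonium trifluoromethanesulfonate F5 is made from 6, mesitylene, mCPBA and TfOH. It arylates the enol silane 9 directly with Cu(OTf)2 (10 mol %) and 2,6‑di‑tert‑butylpyridine in CH2Cl2 at 23 °C, the mesityl group staying on iodine. This comes back to the route at 11, which is saponified and equilibrated as before.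

Step 7 (the proposed new step). The Lewis acid may instead activate the diazoketone toward attack by the neighbouring electron‑rich dimethoxyphenyl ring (tetralone formation), or the alkenyl bridge carbon may migrate. The fallback uses two known reactions and sets out from 14: LiN(SiMe3)2 in THF at −78 °C effects the aldol‑type addition of the diazo carbon to the ring ketone and gives the bicyclic 3‑diazo‑4‑hydroxy ketone F4. Rh2(OAc)4 (1 mol %) in CH2Cl2 at 23 °C then converts it, by the known 1,2‑shift of β‑hydroxy‑α‑diazo ketones to 1,3‑diketones, into the same ring‑expanded diketone, coming back to the route at 16.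

**Further compounds**
F1 | step 4 | racemic methyl (1S,2R,6S)‑ and (1R,2S,6R)‑2‑(3,5‑dimethoxyphenyl)‑6‑[(E)‑2‑(4‑methoxyphenyl)ethenyl]‑4‑{[tri(propan‑2‑yl)silyl]oxy}cyclohex‑3‑ene‑1‑carboxylate | COC(=O)[C@@H]1[C@H](c2cc(OC)cc(OC)c2)C=C(O[Si](C(C)C)(C(C)C)C(C)C)C[C@H]1/C=C/c1ccc(OC)cc1.COC(=O)[C@H]1[C@@H](c2cc(OC)cc(OC)c2)C=C(O[Si](C(C)C)(C(C)C)C(C)C)C[C@@H]1/C=C/c1ccc(OC)cc1
F2 | step 4 | racemic (1R,2R,3S,6S)‑ and (1S,2S,3R,6R)‑2‑(3,5‑dimethoxyphenyl)‑3‑(4‑methoxyphenyl)‑6‑[(E)‑2‑(4‑methoxyphenyl)ethenyl]‑4‑oxocyclohexane‑1‑carboxylic acid | O=C1C[C@@H](/C=C/c2ccc(OC)cc2)[C@@H](C(=O)O)[C@H](c2cc(OC)cc(OC)c2)[C@H]1c1ccc(OC)cc1.O=C1C[C@H](/C=C/c2ccc(OC)cc2)[C@H](C(=O)O)[C@@H](c2cc(OC)cc(OC)c2)[C@@H]1c1ccc(OC)cc1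
F3 | step 4 | 1‑phenylethylammonium (1R,2R,3S,6S)‑2‑(3,5‑dimethoxyphenyl)‑3‑(4‑methoxyphenyl)‑6‑[(E)‑2‑(4‑methoxyphenyl)ethenyl]‑4‑oxocyclohexane‑1‑carboxylate (the cation, a single enantiomer, is drawn without its configuration) | O=C1C[C@@H](/C=C/c2ccc(OC)cc2)[C@@H](C(=O)[O-])[C@H](c2cc(OC)cc(OC)c2)[C@H]1c1ccc(OC)cc1.CC([NH3+])c1ccccc1
F4 | step 7 | 3‑diazo‑4‑hydroxy‑6‑(3,5‑dimethoxyphenyl)‑5‑(4‑methoxyphenyl)‑7‑[(E)‑2‑(4‑methoxyphenyl)ethenyl]bicyclo[2.2.2]octan‑2‑one (centres as in 14) | O[C@@]12C[C@@H](/C=C/c3ccc(OC)cc3)[C@@H](C(=O)C1=[N+]=[N-])[C@H](c1cc(OC)cc(OC)c1)[C@H]2c1ccc(OC)cc1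
F5 | step 5 | (4‑methoxyphenyl)(2,4,6‑trimethylphenyl)iodonium trifluoromethanesulfonate | COc1ccc(cc1)[I+]c1c(C)cc(C)cc1C.[O-]S(=O)(=O)C(F)(F)F
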